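**Retrosynthetic overview**
1. 15 ⇒ 14 (last step): ring C is closed through the C4–C4a bond and C3–H is created in the same operation, by a photoenzymatic aryl-radical cyclisation in a flavin-dependent ene-reductase; 14 is achiral and unprotected.
2. Enabling feature: C3 is a methine bearing ring B, and C4 is an unsubstituted CH2 bonded to C4a, which lies ortho to O1. An O1–C2–C3(=C4H2) 2-arylallyl ether on a C4a radical therefore closes ring C at C4 and leaves a ring-B-stabilised tertiary benzylic radical at C3, the only stereocentre.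
3. 14 ⇒ 13 ⇒ 12: desilylation, then Wittig methylenation of an aryloxymethyl ketone; 12 ⇒ 9 + 11 by Williamson formation of O1–C2 (ring B fragment plus ring A fragment).
4. 9 ⇒ 1: C-prenylation of 2,4-dihydroxyacetophenone between its two oxygens, then chromene annulation with prenal, which the prenyl group forces into the linear mode; 11 ⇒ 4-iodoresorcinol.
5. Ring order: rings A and B are bought as arenes; the dimethylpyran ring (ring D) is made in step 2, ring C in step 9.

Key step: step 9

Remark: O1, C2, C3, C4, C4a refer to the chroman unit (rings A and C) of 15, whose stereocentre C3 is (R); 4-iodobenzene-1,3-diol (10) is taken to be a catalogue compound.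

Step 1
Reactants: 1 1-(2,4-dihydroxyphenyl)ethan-1-one; 2 1-bromo-3-methylbut-2-ene (prenyl bromide)
Product: 3 1-[2,4-dihydroxy-3-(3-methylbut-2-en-1-yl)phenyl]ethan-1-one
Conditions: 10% aq. KOH, 0 °C to rt; chromatography
Reagents that add atoms: none
Why: Aqueous-base C-alkylation of an ambident resorcinolate (C-prenylation), in which water favours attack through carbon, preferentially at C3 between the two oxygens, and the O-alkylated and C5-alkylated isomers are removed by chromatography.

Step 2
Reactants: 3 1-[2,4-dihydroxy-3-(3-methylbut-2-en-1-yl)phenyl]ethan-1-one; 4 3-methylbut-2-enal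
Product: 6 1-[7-hydroxy-2,2-dimethyl-8-(3-methylbut-2-en-1-yl)-2H-chromen-6-yl]ethan-1-one, via ortho-quinone methide 5 (not isolated)
Conditions: ethylenediammonium diacetate (cat.), xylene, 140 °C
Reagents that add atoms: none
Why: Knoevenagel-type condensation followed by oxa-6π electrocyclisation (formal [3+3] chromene annulation), which can only give the linear pyran because the prenyl group blocks C3 and C5 is the sole free position ortho to the non-chelated 4-hydroxyl.

Step 3
Reactants: 6 1-[7-hydroxy-2,2-dimethyl-8-(3-methylbut-2-en-1-yl)-2H-chromen-6-yl]ethan-1-one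
Product: 7 1-[2,2-dimethyl-8-(3-methylbut-2-en-1-yl)-7-[(triisopropylsilyl)oxy]-2H-chromen-6-yl]ethan-1-one
Conditions: iPr3SiOTf, 2,6-lutidine, CH2Cl2, 0 °C to rt
Reagents that add atoms: triisopropylsilyl trifluoromethanesulfonate, CC(C)[Si](OS(=O)(=O)C(F)(F)F)(C(C)C)C(C)C
Why: Silylation of a hindered, hydrogen-bonded phenol with a silyl triflate, giving an ether that keeps the ortho-oxygen from displacing the α-halide later (benzofuranone formation) and that fluoride removes without acid.

Step 4
Reactants: 7 1-[2,2-dimethyl-8-(3-methylbut-2-en-1-yl)-7-[(triisopropylsilyl)oxy]-2H-chromen-6-yl]ethan-1-one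
Product: 9 2-bromo-1-[2,2-dimethyl-8-(3-methylbut-2-en-1-yl)-7-[(triisopropylsilyl)oxy]-2H-chromen-6-yl]ethan-1-one, via trimethylsilyl enol ether 8 (not isolated)
Conditions: LiN(SiMe3)2, Me3SiCl, THF, −78 °C; then N-bromosuccinimide (1.0 equiv), −78 °C
Reagents that add atoms: chlorotrimethylsilane, C[Si](C)(C)Cl (atoms in 8 only); N-bromosuccinimide, O=C1CCC(=O)N1Br
Why: α-Bromination of a ketone through its silyl enol ether, which is far more nucleophilic than the prenyl and chromene double bonds, so one equivalent of electrophilic bromine at low temperature should react only at the α-carbon.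

Step 5
Reactants: 10 4-iodobenzene-1,3-diol
Product: 11 2-iodo-5-[(triisopropylsilyl)oxy]phenol
Conditions: iPr3SiCl (1.0 equiv), imidazole, CH2Cl2/DMF, 0 °C
Reagents that add atoms: chlorotriisopropylsilane, CC(C)[Si](Cl)(C(C)C)C(C)C
Why: Regioselective mono-silylation, in which the bulky silyl chloride should react at the hydroxyl para to iodine because the hydroxyl ortho to iodine is shielded.

Step 6
Reactants: 9 2-bromo-1-[2,2-dimethyl-8-(3-methylbut-2-en-1-yl)-7-[(triisopropylsilyl)oxy]-2H-chromen-6-yl]ethan-1-one; 11 2-iodo-5-[(triisopropylsilyl)oxy]phenol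
Product: 12 1-[2,2-dimethyl-8-(3-methylbut-2-en-1-yl)-7-[(triisopropylsilyl)oxy]-2H-chromen-6-yl]-2-{2-iodo-5-[(triisopropylsilyl)oxy]phenoxy}ethan-1-one
Conditions: K2CO3, acetone, rt
Reagents that add atoms: none
Why: Williamson ether synthesis (SN2 of a phenoxide on an α-bromo ketone), which forms the O1–C2 bond under mild carbonate conditions that the silyl ethers and the aryl iodide tolerate.

Step 7
Reactants: 12 1-[2,2-dimethyl-8-(3-methylbut-2-en-1-yl)-7-[(triisopropylsilyl)oxy]-2H-chromen-6-yl]-2-{2-iodo-5-[(triisopropylsilyl)oxy]phenoxy}ethan-1-one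
Product: 13 6-[3-{2-iodo-5-[(triisopropylsilyl)oxy]phenoxy}prop-1-en-2-yl]-2,2-dimethyl-8-(3-methylbut-2-en-1-yl)-7-[(triisopropylsilyl)oxy]-2H-chromene
Conditions: Ph3PCH3Br, KOtBu, THF, 0 °C to rt
Reagents that add atoms: methyltriphenylphosphonium bromide, C[P+](c1ccccc1)(c1ccccc1)c1ccccc1.[Br-]
Why: Wittig methylenation turns the ketone carbon (future C3) into the 1,1-disubstituted alkene whose CH2 terminus becomes C4, the unstabilised ylide being expected to add to the carbonyl faster than it enolises it.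

Step 8
Reactants: 13 6-[3-{2-iodo-5-[(triisopropylsilyl)oxy]phenoxy}prop-1-en-2-yl]-2,2-dimethyl-8-(3-methylbut-2-en-1-yl)-7-[(triisopropylsilyl)oxy]-2H-chromene
Product: 14 6-[3-(5-hydroxy-2-iodophenoxy)prop-1-en-2-yl]-2,2-dimethyl-8-(3-methylbut-2-en-1-yl)-2H-chromen-7-ol
Conditions: Bu4NF, AcOH (1:1, 2.2 equiv), THF, 0 °C to rt
Reagents that add atoms: none
Why: Fluoride cleavage of aryl silyl ethers, buffered with acetic acid so that the electron-rich styrene, the prenyl group, the chromene and the allyl aryl ether see neither acid nor strong base.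

Step 9
Reactants: 14 6-[3-(5-hydroxy-2-iodophenoxy)prop-1-en-2-yl]-2,2-dimethyl-8-(3-methylbut-2-en-1-yl)-2H-chromen-7-ol
Product: 15 6-[(3R)-7-hydroxy-3,4-dihydro-2H-chromen-3-yl]-2,2-dimethyl-8-(3-methylbut-2-en-1-yl)-2H-chromen-7-ol
Conditions: flavin mononucleotide-dependent ene-reductase (old yellow enzyme family; (R)-delivering member of a screened panel), NADP+ (cat.), glucose dehydrogenase, D-glucose, KH2PO4/K2HPO4 buffer pH 8.0, 10% DMSO, blue LEDs (450 nm), N2, 25 °C
Reagents that add atoms: none
Why: Proposed new method: the enzyme-bound flavin hydroquinone, excited by visible light, transfers one electron to the aryl iodide of 14, the C–I bond breaks, the ring A radical at C4a adds to the unsubstituted alkene terminus C4, and the resulting C3 radical takes a hydrogen atom from N5–H of the flavin semiquinone; the closest known reaction types are the photoenzymatic reductive radical cyclisations and hydroalkylations of α-substituted styrenes run in ene-reductases from α-halo carbonyl compounds, which end in the same flavin-to-benzylic-radical hydrogen transfer, and tin-hydride cyclisations of 2-halophenyl allyl ethers, the aryl iodide as radical source in this enzyme class being the new element. Ring C closes in the 6-endo-trig mode through the C4a–C4 bond. The only stereocentre, C3, is set not in the C–C bond formation but in the terminating hydrogen-atom transfer, so it is controlled by the protein, which holds the planar tertiary benzylic radical with one face toward the flavin; the enzyme that delivers hydrogen to the face giving (R) is taken from a panel of enantiocomplementary ene-reductases. The step needs 6-endo over 5-exo closure and cyclisation before the aryl radical is reduced: the ring B aryl group on the internal alkene carbon hinders attack there and makes the 6-endo adduct a tertiary benzylic radical, and the short O1–C2–C3 tether should make closure faster than any bimolecular quench. A small-molecule hydrogen donor would give the racemate, which is the reason for the enzyme, and the free phenols, the prenyl group and the chromene should be inert to reduced flavin and to 450 nm light.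

**Compound list**
1 | 1-(2,4-dihydroxyphenyl)ethan-1-one | CC(=O)c1ccc(O)cc1O | starting material
2 | 1-bromo-3-methylbut-2-ene | CC(C)=CCBr | starting material
3 | 1-[2,4-dihydroxy-3-(3-methylbut-2-en-1-yl)phenyl]ethan-1-one | CC(=O)c1ccc(O)c(CC=C(C)C)c1O | intermediate
4 | 3-methylbut-2-enal | CC(C)=CC=O | starting material
5 | 4-acetyl-3-hydroxy-2-(3-methylbut-2-en-1-yl)-6-(3-methylbut-2-en-1-ylidene)cyclohexa-2,4-dien-1-one (ortho-quinone methide, alkene geometry not defined, not isolated) | CC(=O)C1=CC(=CC=C(C)C)C(=O)C(CC=C(C)C)=C1O | intermediate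
6 | 1-[7-hydroxy-2,2-dimethyl-8-(3-methylbut-2-en-1-yl)-2H-chromen-6-yl]ethan-1-one | CC(C)=CCc1c(O)c(C(C)=O)cc2c1OC(C)(C)C=C2 | intermediate
7 | 1-[2,2-dimethyl-8-(3-methylbut-2-en-1-yl)-7-[(triisopropylsilyl)oxy]-2H-chromen-6-yl]ethan-1-one | CC(C)=CCc1c(O[Si](C(C)C)(C(C)C)C(C)C)c(C(C)=O)cc2c1OC(C)(C)C=C2 | intermediate
8 | {[1-(2,2-dimethyl-8-(3-methylbut-2-en-1-yl)-7-[(triisopropylsilyl)oxy]-2H-chromen-6-yl)ethenyl]oxy}trimethylsilane (not isolated) | CC(C)=CCc1c(O[Si](C(C)C)(C(C)C)C(C)C)c(C(=C)O[Si](C)(C)C)cc2c1OC(C)(C)C=C2 | intermediate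
9 | 2-bromo-1-[2,2-dimethyl-8-(3-methylbut-2-en-1-yl)-7-[(triisopropylsilyl)oxy]-2H-chromen-6-yl]ethan-1-one | CC(C)=CCc1c(O[Si](C(C)C)(C(C)C)C(C)C)c(C(=O)CBr)cc2c1OC(C)(C)C=C2 | intermediate
10 | 4-iodobenzene-1,3-diol | Oc1ccc(I)c(O)c1 | starting material
11 | 2-iodo-5-[(triisopropylsilyl)oxy]phenol | Oc1cc(O[Si](C(C)C)(C(C)C)C(C)C)ccc1I | intermediate
12 | 1-[2,2-dimethyl-8-(3-methylbut-2-en-1-yl)-7-[(triisopropylsilyl)oxy]-2H-chromen-6-yl]-2-{2-iodo-5-[(triisopropylsilyl)oxy]phenoxy}ethan-1-one | CC(C)=CCc1c(O[Si](C(C)C)(C(C)C)C(C)C)c(C(=O)COc3cc(O[Si](C(C)C)(C(C)C)C(C)C)ccc3I)cc2c1OC(C)(C)C=C2 | intermediate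
13 | 6-[3-{2-iodo-5-[(triisopropylsilyl)oxy]phenoxy}prop-1-en-2-yl]-2,2-dimethyl-8-(3-methylbut-2-en-1-yl)-7-[(triisopropylsilyl)oxy]-2H-chromene | CC(C)=CCc1c(O[Si](C(C)C)(C(C)C)C(C)C)c(C(=C)COc3cc(O[Si](C(C)C)(C(C)C)C(C)C)ccc3I)cc2c1OC(C)(C)C=C2 | intermediate
14 | 6-[3-(5-hydroxy-2-iodophenoxy)prop-1-en-2-yl]-2,2-dimethyl-8-(3-methylbut-2-en-1-yl)-2H-chromen-7-ol (achiral) | CC(C)=CCc1c(O)c(C(=C)COc3cc(O)ccc3I)cc2c1OC(C)(C)C=C2 | intermediate
15 | 6-[(3R)-7-hydroxy-3,4-dihydro-2H-chromen-3-yl]-2,2-dimethyl-8-(3-methylbut-2-en-1-yl)-2H-chromen-7-ol | CC(C)=CCc1c(O)c([C@@H]2COc3cc(O)ccc3C2)cc2c1OC(C)(C)C=C2 | target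

**Step count**
Total steps: 9. Longest linear sequence: 8 steps (1, 2, 3, 4, 6, 7, 8, 9).

**Steps most likely to fail**

Step 9 (Proposed new method). Electron transfer from the excited flavin to the electron-rich aryl iodide may be too slow, the aryl radical may be reduced before it cyclises, 5-exo closure followed by early hydrogen transfer may compete, or hydrogen delivery may be poorly face-selective. The fallback uses known organoboron chemistry and fixes the regiochemistry by anti-Markovnikov hydroboration; it sets out from 13 and comes back at 15. Hydroboration of the 1,1-disubstituted alkene of 13 with 9-borabicyclo[3.3.1]nonane (THF, rt) should give the primary B-alkyl-9-borabicyclo[3.3.1]nonane adduct F1. Intramolecular B-alkyl Suzuki–Miyaura coupling (PdCl2(dppf), K3PO4, THF/DMF/H2O, 60 °C) should then close ring C at C4–C4a to the racemic bis-silyl isoflavan F2. Bu4NF/AcOH in THF should give the racemic diphenol F3, from which 15 would be obtained by preparative supercritical-fluid chromatography on an amylose tris(3,5-dimethylphenylcarbamate) phase.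

Step 4. Electrophilic bromine may add to the chromene or prenyl double bond or brominate twice, and further on the hindered, enolisable ketone 12 may resist methylenation. The fallback avoids both the α-halo ketone and the Wittig step; it sets out from 7 and comes back at 13. Enolisation and triflation of 7 (KN(SiMe3)2, PhNTf2, THF, −78 °C) should give the enol triflate F4. Methoxycarbonylation (Pd(OAc)2, PPh3, CO 1 atm, MeOH, Et3N, DMF, 50 °C) should give the methyl 2-arylacrylate F5, and 1,2-reduction (iBu2AlH, CH2Cl2, −78 °C) the 2-arylallyl alcohol F6. Mitsunobu etherification of F6 with 11 (PPh3, diisopropyl azodicarboxylate, THF, 0 °C) should give 13.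

Step 1. O-alkylation, alkylation at C5 and double alkylation compete with alkylation at C3. The fallback delivers the prenyl group by a sigmatropic shift that can only reach C3; it sets out from 1 and comes back at 3. Selective protection of the non-chelated hydroxyl (MeOCH2Cl, K2CO3, acetone) should give the 4-methoxymethyl ether F7. O-alkylation of the chelated hydroxyl with 3-chloro-3-methylbut-1-yne (DBU, CuCl2 cat., MeCN) should give the propargyl ether F8, and semi-hydrogenation (H2, Pd/CaCO3 poisoned with Pb(OAc)2, quinoline, EtOAc) the 1,1-dimethylallyl ether F9. Aromatic Claisen rearrangement (PhNEt2, 130 °C) to C3, the only free ortho position, should give the 3-prenyl phenol F10, and HCl in MeOH at rt should release 3.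

**Further compounds**
F1 | step 9 | 9-[2-{2,2-dimethyl-8-(3-methylbut-2-en-1-yl)-7-[(triisopropylsilyl)oxy]-2H-chromen-6-yl}-3-{2-iodo-5-[(triisopropylsilyl)oxy]phenoxy}propyl]-9-borabicyclo[3.3.1]nonane (racemic) | CC(C)=CCc1c(O[Si](C(C)C)(C(C)C)C(C)C)c(C(CB5C6CCCC5CCC6)COc3cc(O[Si](C(C)C)(C(C)C)C(C)C)ccc3I)cc2c1OC(C)(C)C=C2
F2 | step 9 | racemic 2,2-dimethyl-8-(3-methylbut-2-en-1-yl)-7-[(triisopropylsilyl)oxy]-6-{7-[(triisopropylsilyl)oxy]-3,4-dihydro-2H-chromen-3-yl}-2H-chromene | CC(C)=CCc1c(O[Si](C(C)C)(C(C)C)C(C)C)c(C3COc4cc(O[Si](C(C)C)(C(C)C)C(C)C)ccc4C3)cc2c1OC(C)(C)C=C2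
F3 | step 9 | racemic 6-(7-hydroxy-3,4-dihydro-2H-chromen-3-yl)-2,2-dimethyl-8-(3-methylbut-2-en-1-yl)-2H-chromen-7-ol | CC(C)=CCc1c(O)c(C3COc4cc(O)ccc4C3)cc2c1OC(C)(C)C=C2
F4 | step 4 | 1-[2,2-dimethyl-8-(3-methylbut-2-en-1-yl)-7-[(triisopropylsilyl)oxy]-2H-chromen-6-yl]ethenyl trifluoromethanesulfonate | CC(C)=CCc1c(O[Si](C(C)C)(C(C)C)C(C)C)c(C(=C)OS(=O)(=O)C(F)(F)F)cc2c1OC(C)(C)C=C2
F5 | step 4 | methyl 2-[2,2-dimethyl-8-(3-methylbut-2-en-1-yl)-7-[(triisopropylsilyl)oxy]-2H-chromen-6-yl]prop-2-enoate | CC(C)=CCc1c(O[Si](C(C)C)(C(C)C)C(C)C)c(C(=C)C(=O)OC)cc2c1OC(C)(C)C=C2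
F6 | step 4 | 2-[2,2-dimethyl-8-(3-methylbut-2-en-1-yl)-7-[(triisopropylsilyl)oxy]-2H-chromen-6-yl]prop-2-en-1-ol | CC(C)=CCc1c(O[Si](C(C)C)(C(C)C)C(C)C)c(C(=C)CO)cc2c1OC(C)(C)C=C2
F7 | step 1 | 1-[2-hydroxy-4-(methoxymethoxy)phenyl]ethan-1-one | CC(=O)c1ccc(OCOC)cc1O
F8 | step 1 | 1-[4-(methoxymethoxy)-2-[(2-methylbut-3-yn-2-yl)oxy]phenyl]ethan-1-one | CC(=O)c1ccc(OCOC)cc1OC(C)(C)C#C
F9 | step 1 | 1-[4-(methoxymethoxy)-2-[(2-methylbut-3-en-2-yl)oxy]phenyl]ethan-1-one | CC(=O)c1ccc(OCOC)cc1OC(C)(C)C=C
F10 | step 1 | 1-[2-hydroxy-4-(methoxymethoxy)-3-(3-methylbut-2-en-1-yl)phenyl]ethan-1-one | CC(=O)c1ccc(OCOC)c(CC=C(C)C)c1O
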